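Cuts, in retrosynthetic order: the C15–O acyl bond; the C8–C17 bond (carboxyl from CO on the Δ7 enol triflate of the 17-nor-8-ketone 15); then, in one stroke, C9–C10 together with a return of the C4–C5 bond of ring A to C10; last, C7–C8.
That stroke shrinks ring A (C1–C5, C10) to a 1,2,2-trimethylcyclopentane (C1–C4, C10) with C5 outside the ring. A temporary oxolane oxygen ties C5 to C8, so leaving group and enol nucleophile are one functional group (13).
Feature that allows it: C5 lies between two fully substituted carbons, C4 (gem-dimethyl) and C10 (angular methyl). A cation at an exocyclic C5 therefore pulls C4 over from C10 and gives the tertiary C10 cation of labdane biogenesis, with no functional group left in ring A.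
Forward: cyclopentane from camphoric acid (steps 1–3), side chain by carbocupration (4–5), union at C7–C8 (6), carbinol and oxolane (7–8), ring A (five to six) and ring B together in step 9, then triflate, reduction, carbonylation and acylation (10–13).
Stereochemistry: C10 of (1S,3R)-camphoric acid and a CBS reduction (C5) are relayed by two inversions into C5 and C10 of the trans-decalin. C9 follows from the Z enol geometry and is held by equilibration. The 13E alkene comes from a syn-carbocupration.

Key step: step 9

Remark: labdane numbering is used for the atoms of all compounds, precursors included (C1–C10 decalin carbons, C11–C16 side chain, C17 carboxyl carbon, C18–C20 methyl groups).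
Assumption: 1, 6 and 7 are bought.

Step 1
Reactants: 1 (1S,3R)-camphoric acid
Product: 2 (1S,5R)-camphoric anhydride
Conditions: Ac2O, reflux
Reagents that add atoms: none
Why: Dehydrative closure of a cis-1,3-dicarboxylic acid to its six-membered cyclic anhydride with acetic anhydride is routine and touches neither stereocentre.

Step 2
Reactants: 2 (1S,5R)-camphoric anhydride
Product: 4 (1S)-1,2,2-trimethylcyclopentane-1-carboxylic acid, via Barton ester 3 (not isolated)
Conditions: 1-hydroxypyridine-2(1H)-thione, DMAP (cat.), CH2Cl2, dark, 23 °C; then t-BuSH, visible light, 23 °C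
Reagents that add atoms: none
Why: The thiohydroxamic acid should open the anhydride at the less hindered carbonyl on the tertiary carbon C3, as amines and alcohols do, and the O-acyl thiohydroxamate then undergoes Barton reductive decarboxylation (radical chain, hydrogen from the thiol), which removes the only superfluous carbon and leaves the quaternary centre C10 (S) untouched.

Step 3
Reactants: 4 (1S)-1,2,2-trimethylcyclopentane-1-carboxylic acid
Product: 5 1-[(1S)-1,2,2-trimethylcyclopentyl]prop-2-en-1-one
Conditions: vinyllithium (3 equiv, made from tetravinyltin and n-BuLi), Et2O, 0 → 23 °C; inverse quench into cold 1 M HCl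
Reagents that add atoms: vinyllithium, [Li]C=C
Why: Addition of an organolithium to a lithium carboxylate stops at the dilithium gem-diolate, so the vinyl ketone appears only on the acidic quench (ketone synthesis from carboxylic acids and organolithiums), and C10 has no way to epimerise.

Step 4
Reactants: 6 (4-bromobut-1-yn-1-yl)trimethylsilane; 7 methyl but-2-ynoate
Product: 9 methyl (2E)-3-methyl-7-(trimethylsilyl)hept-2-en-6-ynoate, via Grignard reagent 8 (not isolated)
Conditions: Mg, THF; CuBr·SMe2 (1 equiv), −40 °C; 7, −78 °C; aq. NH4Cl at −78 °C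
Reagents that add atoms: none
Why: Syn-carbocupration of an alkynoate at low temperature, followed by protonation with retention, places the new chain trans to the ester and so fixes the 13E geometry.

Step 5
Reactants: 9 methyl (2E)-3-methyl-7-(trimethylsilyl)hept-2-en-6-ynoate
Product: 10 methyl (2E)-3-methylhept-2-en-6-ynoate
Conditions: K2CO3 (cat.), MeOH, 23 °C
Reagents that add atoms: none
Why: Methanolysis of the alkynyl C–Si bond with catalytic carbonate is routine, and transesterification is degenerate because the ester is a methyl ester.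

Step 6
Reactants: 5 1-[(1S)-1,2,2-trimethylcyclopentyl]prop-2-en-1-one; 10 methyl (2E)-3-methylhept-2-en-6-ynoate
Product: 11 methyl (2E)-3-methyl-10-oxo-10-[(1S)-1,2,2-trimethylcyclopentyl]dec-2-en-6-ynoate
Conditions: Pd(OAc)2 (5 mol %), PMe3 (20 mol %), acetone, 60 °C
Reagents that add atoms: none
Why: Palladium-catalysed conjugate addition of terminal alkynes to vinyl ketones (hydroalkynylation) forms C7–C8 under neutral conditions, because the unsubstituted β-carbon of 5 stays open despite the bulky acyl group and the β,β-disubstituted enoate of 10 is no acceptor.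

Step 7
Reactants: 11 methyl (2E)-3-methyl-10-oxo-10-[(1S)-1,2,2-trimethylcyclopentyl]dec-2-en-6-ynoate
Product: 12 methyl (2E,10S)-10-hydroxy-3-methyl-10-[(1S)-1,2,2-trimethylcyclopentyl]dec-2-en-6-ynoate
Conditions: (R)-Me-CBS oxazaborolidine (20 mol %), BH3·SMe2, THF, −30 °C, slow addition of 11; MeOH, then water
Reagents that add atoms: none
Why: The Corey–Bakshi–Shibata reduction distinguishes the tertiary alkyl group from the primary chain as it does in pinacolone, the (R)-catalyst delivers hydride to give the (5S)-carbinol, and ketone reduction at the catalyst should outrun hydroboration of the alkyne at this temperature.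

Step 8
Reactants: 12 methyl (2E,10S)-10-hydroxy-3-methyl-10-[(1S)-1,2,2-trimethylcyclopentyl]dec-2-en-6-ynoate
Product: 13 methyl (2E,6Z)-3-methyl-6-{(5S)-5-[(1S)-1,2,2-trimethylcyclopentyl]oxolan-2-ylidene}hex-2-enoate
Conditions: AuCl (5 mol %), K2CO3 (10 mol %), MeCN, 23 °C
Reagents that add atoms: none
Why: 5-exo-dig anti-oxyauration of a 4-alkyn-1-ol followed by protodeauration is a known route to (Z)-2-alkylidene oxolanes, the ring size fixes oxygen on C8, and the carbonate buffer keeps the double bond exocyclic.

Step 9
Reactants: 13 methyl (2E,6Z)-3-methyl-6-{(5S)-5-[(1S)-1,2,2-trimethylcyclopentyl]oxolan-2-ylidene}hex-2-enoate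
Product: 15 methyl (2E)-3-methyl-5-[(1R,4aS,8aS)-5,5,8a-trimethyl-2-oxodecahydronaphthalen-1-yl]pent-2-enoate, via ring-enlarged C10 cation 14 (not isolated)
Conditions: Me3SiNTf2 (20 mol %), 2,6-di-tert-butyl-4-methylpyridine (30 mol %), CH2Cl2 (0.01 M), −78 → −20 °C; aq. NaHCO3; then K2CO3 (cat.), MeOH, 23 °C
Reagents that add atoms: none
Why: Proposed new method: Me3Si+ from the catalyst binds the enol-ether oxygen of 13, heterolysis of the activated C5–O bond is coupled to a Wagner–Meerwein shift of the antiperiplanar C10–C4 bond, which inserts C5 into the cyclopentane (five to six, ring A) and gives the tertiary C10 cation 14 beside a regiodefined Z silyl enol ether, C9 of which adds to C10, and loss of Me3Si+ from the silyloxocarbenium ion gives 15 and returns the catalyst. The closest known reaction types are the Lewis-acid [1,3] O-to-C (Petasis–Ferrier type) rearrangement of cyclic enol ethers through a cation/enolate pair, the retropinacol shift of neopentyl-type secondary alcohols (3-hydroxy-4,4-dimethyl triterpenoids), the tert-alkylation of silyl enol ethers by tertiary cations and the SnCl4 closure of monocyclic cyclogeranyl β-keto esters, through this same C10 cation, to trans-decalones. Ring A arises by the 1,2-shift and ring B by a 6-(enolendo) attack on the trigonal C10 through a chair transition state with the C5 chain equatorial, while the temporary oxolane is opened. C5 is set by inversion at the (5S)-carbinol carbon, C10 by arrival of C9 anti to the departing C4 (a second inversion that leads to the trans-decalin only from the (5S,10S) diastereomer and agrees with the chair preference of the free cation), and C9 by the Z enol geometry that puts C11 equatorial, backed by base equilibration next to the ketone. The step needs migration of C4 and not of C1 or the methyl group, which is secured because C4 is the most substituted group, lies anti to oxygen in a low-energy rotamer and is the only one whose shift removes the C4/C10 quaternary–quaternary contact; it needs C- before O-attack and capture before proton loss, which is secured by a neutral, non-basic silyl enol ether held within reach, a non-basic NTf2 counter-ion and a hindered pyridine that only traps protons and so keeps the double bond of 13 exocyclic. The side chain is carried as the C15 methyl ester because an allylic ester or ether there would ionise before the C5–O bond.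

Step 10
Reactants: 15 methyl (2E)-3-methyl-5-[(1R,4aS,8aS)-5,5,8a-trimethyl-2-oxodecahydronaphthalen-1-yl]pent-2-enoate
Product: 17 Δ7 enol triflate of 15 (5S,9R,10S; C8–OTf), via potassium enolate 16 (not isolated)
Conditions: KN(SiMe3)2 (1.05 equiv), THF, −78 °C; PhNTf2, −78 → 0 °C; aq. NH4Cl
Reagents that add atoms: N-phenylbis(trifluoromethanesulfonimide), O=S(=O)(N(c1ccccc1)S(=O)(=O)C(F)(F)F)C(F)(F)F
Why: Kinetic deprotonation of a 2-alkylcyclohexanone by a hindered amide base takes the less hindered C7–H, O-triflation of the enolate fixes the Δ7 position of the double bond, and the ketone is more acidic than the γ-positions of the enoate.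

Step 11
Reactants: 17 Δ7 enol triflate of 15
Product: 18 15-hydroxy-17-norlabda-7,13E-dien-8-yl triflate (5S,9R,10S)
Conditions: i-Bu2AlH (2.5 equiv), CH2Cl2, −78 °C; aq. Rochelle salt
Reagents that add atoms: none
Why: i-Bu2AlH reduces α,β-unsaturated esters in 1,2-fashion to allylic alcohols at low temperature with retention of alkene geometry, and enol triflates are inert to it.

Step 12
Reactants: 18 15-hydroxy-17-norlabda-7,13E-dien-8-yl triflate
Product: 19 15-hydroxylabda-7,13E-dien-17-oic acid (5S,9R,10S)
Conditions: Pd(OAc)2 (5 mol %), dppf (10 mol %), CO (1 atm), Et3N, DMF–H2O, 60 °C; dilute HCl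
Reagents that add atoms: carbon monoxide, [C-]#[O+]; water, O
Why: Oxidative addition of zerovalent palladium to the enol triflate, CO insertion and hydrolysis of the acylpalladium species (hydroxycarbonylation) give the conjugated acid, and a free allylic alcohol is not ionised by palladium, which is why the acyl group is put on afterwards.

Step 13
Reactants: 19 15-hydroxylabda-7,13E-dien-17-oic acid
Product: 21 15-(2-methylpropanoyloxy)labda-7,13E-dien-17-oic acid (5S,9R,10S), via mixed anhydride 20 (not isolated)
Conditions: (i-PrCO)2O (3 equiv), pyridine, DMAP (cat.), CH2Cl2, 0 → 23 °C; then THF–aq. NaHCO3, 23 °C; dilute HCl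
Reagents that add atoms: isobutyric anhydride, CC(C)C(=O)OC(=O)C(C)C
Why: The primary allylic alcohol is acylated under DMAP catalysis, and the mixed anhydride that forms at the carboxyl group is hydrolysed again in the aqueous bicarbonate stage, which leaves the free acid.

Compound list
1 | (1S,3R)-1,2,2-trimethylcyclopentane-1,3-dicarboxylic acid, (−)-camphoric acid | C[C@]1(C(=O)O)CC[C@@H](C(=O)O)C1(C)C | starting material
2 | (1S,5R)-1,8,8-trimethyl-3-oxabicyclo[3.2.1]octane-2,4-dione, camphoric anhydride | C[C@]1(C(=O)OC2=O)CC[C@@H]2C1(C)C | intermediate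
3 | (1S,3R)-1,2,2-trimethyl-3-{[(2-thioxopyridin-1(2H)-yl)oxy]carbonyl}cyclopentane-1-carboxylic acid, Barton ester | C[C@]1(C(=O)O)CC[C@@H](C(=O)ON2C=CC=CC2=S)C1(C)C | intermediate
4 | (1S)-1,2,2-trimethylcyclopentane-1-carboxylic acid | C[C@]1(C(=O)O)CCCC1(C)C | intermediate
5 | 1-[(1S)-1,2,2-trimethylcyclopentyl]prop-2-en-1-one | C[C@]1(C(=O)C=C)CCCC1(C)C | intermediate
6 | (4-bromobut-1-yn-1-yl)trimethylsilane | C[Si](C)(C)C#CCCBr | starting material
7 | methyl but-2-ynoate | CC#CC(=O)OC | starting material
8 | [4-(trimethylsilyl)but-3-yn-1-yl]magnesium bromide | C[Si](C)(C)C#CCC[Mg]Br | intermediate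
9 | methyl (2E)-3-methyl-7-(trimethylsilyl)hept-2-en-6-ynoate | C[Si](C)(C)C#CCC/C(C)=C/C(=O)OC | intermediate
10 | methyl (2E)-3-methylhept-2-en-6-ynoate | C#CCC/C(C)=C/C(=O)OC | intermediate
11 | methyl (2E)-3-methyl-10-oxo-10-[(1S)-1,2,2-trimethylcyclopentyl]dec-2-en-6-ynoate | C[C@]1(C(=O)CCC#CCC/C(C)=C/C(=O)OC)CCCC1(C)C | intermediate
12 | methyl (2E,10S)-10-hydroxy-3-methyl-10-[(1S)-1,2,2-trimethylcyclopentyl]dec-2-en-6-ynoate | C[C@]1([C@@H](O)CCC#CCC/C(C)=C/C(=O)OC)CCCC1(C)C | intermediate
13 | methyl (2E,6Z)-3-methyl-6-{(5S)-5-[(1S)-1,2,2-trimethylcyclopentyl]oxolan-2-ylidene}hex-2-enoate | C[C@]1([C@@H]2CC/C(=C/CC/C(C)=C/C(=O)OC)O2)CCCC1(C)C | intermediate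
14 | ring-enlarged 2,2,6-trimethylcyclohexyl (C10) cation with the (Z)-trimethylsilyl enol ether chain on (R)-C5, bis(triflyl)amide salt | C[C+]1CCCC(C)(C)[C@@H]1CC/C(O[Si](C)(C)C)=C/CC/C(C)=C/C(=O)OC.O=S(=O)([N-]S(=O)(=O)C(F)(F)F)C(F)(F)F | intermediate
15 | methyl (2E)-3-methyl-5-[(1R,4aS,8aS)-5,5,8a-trimethyl-2-oxodecahydronaphthalen-1-yl]pent-2-enoate (methyl 8-oxo-17-norlabd-13E-en-15-oate) | C/C(=C\C(=O)OC)CC[C@H]1C(=O)CC[C@H]2C(C)(C)CCC[C@]12C | intermediate
16 | potassium Δ7 enolate of 15 | C/C(=C\C(=O)OC)CC[C@H]1C([O-])=CC[C@H]2C(C)(C)CCC[C@]12C.[K+] | intermediate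
17 | methyl 8-(trifluoromethylsulfonyloxy)-17-norlabda-7,13E-dien-15-oate (5S,9R,10S) | C/C(=C\C(=O)OC)CC[C@H]1C(OS(=O)(=O)C(F)(F)F)=CC[C@H]2C(C)(C)CCC[C@]12C | intermediate
18 | 15-hydroxy-17-norlabda-7,13E-dien-8-yl trifluoromethanesulfonate (5S,9R,10S) | C/C(=C\CO)CC[C@H]1C(OS(=O)(=O)C(F)(F)F)=CC[C@H]2C(C)(C)CCC[C@]12C | intermediate
19 | 15-hydroxylabda-7,13E-dien-17-oic acid (5S,9R,10S) | C/C(=C\CO)CC[C@H]1C(C(=O)O)=CC[C@H]2C(C)(C)CCC[C@]12C | intermediate
20 | mixed anhydride of 21 with isobutyric acid | C/C(=C\COC(=O)C(C)C)CC[C@H]1C(C(=O)OC(=O)C(C)C)=CC[C@H]2C(C)(C)CCC[C@]12C | intermediate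
21 | (1R,4aS,8aS)-5,5,8a-trimethyl-1-[(3E)-3-methyl-5-(2-methylpropanoyloxy)pent-3-en-1-yl]-1,4,4a,5,6,7,8,8a-octahydronaphthalene-2-carboxylic acid | C/C(=C\COC(=O)C(C)C)CC[C@H]1C(C(=O)O)=CC[C@H]2C(C)(C)CCC[C@]12C | target

Total step count: 13. Longest linear sequence: 11 (steps 1–3 and 6–13).

Steps most likely to fail

1. Step 9. The hindered secondary C5–O bond may resist heterolysis. Alternatively, the C10 cation may lose a proton or be taken by oxygen before C9 reaches it. The fallback sets out from 13 and comes back at 15, and it separates the events into known operations. Oxalic acid in THF–water hydrolyses the enol ether to the γ-hydroxy ketone F1. HCl/ZnCl2 in CH2Cl2 then converts the neopentyl-type secondary alcohol, as it does pinacolyl alcohol, into the rearranged, ring-enlarged tertiary chloride F2. This uses the same antiperiplanar C4 shift, sets C5 by inversion, and the configuration at C10 is of no account. TiCl4/i-Pr2NEt then forms the titanium enolates on both sides of C8 and ionises the chloride. Only the enolate toward C9 can reach C10 through a six-membered transition state, so the known alkylation of titanium enolates by tertiary halides closes ring B to 15.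

2. Step 8. The alcohol may close 6-endo onto C9, or the exocyclic double bond may drift into the oxolane ring. The fallback sets out from 5 and 7 and comes back at 13, and it places the double bond by olefination.
   - CBS reduction of 5 with the (R)-catalyst gives the allylic alcohol F3.
   - Linear-selective hydroformylation (Rh(acac)(CO)2, Xantphos, CO/H2) gives the lactol F4.
   - Ph3P·HBF4 gives the oxolan-2-ylphosphonium salt F5.
   - The aldehyde partner comes from 7: carbocupration as in step 4, with the Grignard reagent of 2-(2-bromoethyl)-1,3-dioxolane, gives the acetal ester F6, and dilute acid gives the aldehyde F7.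
   - Wittig reaction of the ylide of F5 (KN(SiMe3)2) with F7 forms C8=C9 by construction. It gives 13 as a mixture of alkene isomers, which is tolerable because C9 is equilibrated after step 9.

3. Step 3. The doubly neopentyl lithium carboxylate may resist addition, or the vinyl ketone may be consumed by polymerisation or by conjugate addition during the quench. The fallback sets out from 4 and comes back at 5. LiAlH4 gives the primary alcohol F8, and Swern oxidation gives the aldehyde F9. Vinylmagnesium bromide gives the allylic alcohol F10 as both carbinol epimers, and a second Swern oxidation gives 5.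

Further compounds
F1 | step 9 | methyl (2E,10S)-10-hydroxy-3-methyl-7-oxo-10-[(1S)-1,2,2-trimethylcyclopentyl]dec-2-enoate | C[C@]1([C@@H](O)CCC(=O)CCC/C(C)=C/C(=O)OC)CCCC1(C)C
F2 | step 9 | methyl (2E)-9-[(1S)-2-chloro-2,6,6-trimethylcyclohexyl]-3-methyl-7-oxonon-2-enoate | CC1(Cl)CCCC(C)(C)[C@@H]1CCC(=O)CCC/C(C)=C/C(=O)OC
F3 | step 8 | (1S)-1-[(1S)-1,2,2-trimethylcyclopentyl]prop-2-en-1-ol | C[C@]1([C@@H](O)C=C)CCCC1(C)C
F4 | step 8 | (5S)-5-[(1S)-1,2,2-trimethylcyclopentyl]oxolan-2-ol | C[C@]1([C@@H]2CCC(O)O2)CCCC1(C)C
F5 | step 8 | triphenyl{(5S)-5-[(1S)-1,2,2-trimethylcyclopentyl]oxolan-2-yl}phosphonium tetrafluoroborate | C[C@]1([C@@H]2CCC(O2)[P+](c2ccccc2)(c2ccccc2)c2ccccc2)CCCC1(C)C.F[B-](F)(F)F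
F6 | step 8 | methyl (2E)-5-(1,3-dioxolan-2-yl)-3-methylpent-2-enoate | C/C(=C\C(=O)OC)CCC1OCCO1
F7 | step 8 | methyl (2E)-3-methyl-6-oxohex-2-enoate | C/C(=C\C(=O)OC)CCC=O
F8 | step 3 | [(1S)-1,2,2-trimethylcyclopentyl]methanol | C[C@]1(CO)CCCC1(C)C
F9 | step 3 | (1S)-1,2,2-trimethylcyclopentane-1-carbaldehyde | C[C@]1(C=O)CCCC1(C)C
F10 | step 3 | 1-[(1S)-1,2,2-trimethylcyclopentyl]prop-2-en-1-ol, both carbinol epimers | C[C@]1(C(O)C=C)CCCC1(C)C
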